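(The numbers in the tables were computed from invented constants; the scatter is artificial.)

In the north-east flask the reagent charged stands to the substrate charged as 1.50 to one, so substrate is the limiting reagent there, and a ledger of its moles shows you what to watch.

all flasks: added ligand 15 mM

| flask | substrate | reagent | free catalyst | temperature | remark | time |
|---|---|---|---|---|---|---|
| gamma | 0.050 M (fed, over 4.0 h) | 0.075 M | 5.7 mM | 24 °C | run made earlier |  |
| beta | 0.050 M (fed, over 4.0 h) | 0.075 M | 23 mM | 32 °C | run made earlier |  |
| theta | 0.050 M (fed, over 4.0 h) | 0.12 M | 7.5 mM | 24 °C | run made earlier |  |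
| south | 0.050 M (fed, over 4.0 h) | 0.0750 M | 7.5 mM | 35 °C |  | 4.0 h |
| south-west | 0.050 M (fed, over 1.0 h) | 0.0750 M | 7.5 mM | 20 °C |  | 4.0 h |
| north | 0.20 M (fed, over 2.0 h) | 0.0750 M | 7.5 mM | 35 °C |  | 4.0 h |
| west | 0.050 M (fed, over 4.0 h) | 0.0750 M | 30 mM | 35 °C |  | 4.0 h |
| north-east | 0.050 M (fed, over 12 h) | 0.0750 M | 7.5 mM | 35 °C |  | 4.0 h |
| east | 0.012 M (fed, over 4.0 h) | 0.120 M | 7.5 mM | 35 °C |  | 4.0 h |

| run | time / h | target / % | substrate / % |
|---|---|---|---|
| gamma | 0.250 | 0 | 5 |
| gamma | 0.667 | 0 | 16 |
| gamma | 1.33 | 1 | 31 |
| gamma | 2.50 | 6 | 52 |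
| gamma | 3.00 | 9 | 57 |
| gamma | 5.00 | 24 | 71 |
| beta | 0.250 | 2 | 6 |
| beta | 0.333 | 2 | 7 |
| beta | 0.500 | 0 | 7 |
| beta | 0.833 | 4 | 11 |
| beta | 1.33 | 13 | 13 |
| beta | 2.00 | 26 | 21 |
| beta | 3.00 | 46 | 23 |
| theta | 0.417 | 2 | 10 |
| theta | 0.667 | 1 | 14 |
| theta | 1.33 | 5 | 29 |
| theta | 2.50 | 9 | 46 |
| theta | 5.00 | 34 | 61 |

(readings scatter by 1.5 percentage points)

- the numbers in the tables scatter by 1.5 percentage points (one standard deviation)
- what may be going on: substrate + free catalyst <-> catalyst intermediate A; reagent + catalyst intermediate A -> catalyst intermediate B; catalyst intermediate B <-> by-product + catalyst intermediate C; catalyst intermediate C <-> free catalyst + target; free catalyst + added ligand <-> idle complex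
- percentages count the whole charge, also what has not yet gone in

* all flasks from highest to lowest amount of target, in percent of the substrate charged, at 4.0 h (south / south-west / north / west / north-east / east)
* the amount of target, in percent of the substrate charged of the flask you put first, at 4.0 h
* the amount of target, in percent of the substrate charged of the flask you put last, at 4.0 h

North-east has the longest feed, 12 h, so the ledger opens with substrate still outside: at 4.0 h, 33.3% of the charge has gone in and 66.7% has not. The fed part splits into target and substrate still waiting, and that split needs one number.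

Divide the rise of target by the substrate standing meanwhile and you get a pseudo-first-order constant. Gamma, from 3.00 h to 5.00 h, scaled in proportion to north-east's 7.5 mM of catalyst, gives 0.154 h⁻¹. Beta, from 2.00 h to 3.00 h, scaled the same way, gives 0.296 h⁻¹. Both runs had the same reagent charge, and with the catalyst scaled out I put what remains of their difference down to temperature, which I assume here; carrying it on to 35 °C gives 0.375 h⁻¹. These are readings, with a scatter of 1.5 percentage points on each. The inverse, the mean time a fed mole of substrate stands before it becomes target, is the waiting time, τ = 2.66 h.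

Now solve both ends. Early on, target grows with the square of time; long after the start, it trails the fed amount by the feed rate times τ. Joined, target = feed rate × (t − τ(1 − exp(−t/τ))). Divide by the amount fed, feed rate × t, and the feed rate drops out. My reckoning for north-east at 4.0 h is therefore 48.2% of the fed part as target and 51.7% of it waiting, and with the unfed entry the books close on the whole charge. When you repeat the flask, watch the waiting entry.

The forecast gives west > east > south > north > south-west > north-east, with 72% on top and 12% at the bottom: “only 33% fed, so about 12%”. The forecast's 12% of the charge comes to 36.0% of the fed part, against my 48.2%, so the two differ.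

The flasks give west > east > south > north > south-west > north-east, the forecast's order, with 71.5% on top and 17.2% at the bottom, 5.2 points above the forecast.

    substrate + free catalyst ⇌ catalyst intermediate A (K = 34.8 M⁻¹, k = 3.08 M⁻¹ min⁻¹, Ea = 60.0 kJ mol⁻¹, ΔH = 23.0 kJ mol⁻¹)
    reagent + catalyst intermediate A → catalyst intermediate B (k = 2.04 M⁻¹ min⁻¹, Ea = 58.0 kJ mol⁻¹)
    catalyst intermediate B ⇌ by-product + catalyst intermediate C (K = 0.0702 M, k = 0.137 min⁻¹, Ea = 83.0 kJ mol⁻¹, ΔH = 3.00 kJ mol⁻¹)
    catalyst intermediate C ⇌ free catalyst + target (K = 0.330 M, k = 10.5 min⁻¹, Ea = 77.0 kJ mol⁻¹, ΔH = −27.0 kJ mol⁻¹)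
    free catalyst + added ligand ⇌ idle complex (K = 42.0 M⁻¹, k = 0.610 M⁻¹ min⁻¹, Ea = 64.0 kJ mol⁻¹, ΔH = 15.0 kJ mol⁻¹)
    (constants at 35 °C)

North-east's ledger reads 17.2% target, which is 51.7% of the fed part against the reckoned 48.2%, with 14.2% of the charge as free substrate and 1.89% on the catalyst intermediates. Run the same flask at 50 °C, and the temperature step read from gamma and beta shortens τ to 0.872 h, so the joined formula puts 78.4% of the fed part into target. At 4.00 h that warmer flask holds 26.7% of the charge as target, 80.2% of the fed part, and 5.36% as free substrate.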